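**Plan**

- Retrosynthetic cuts: first the two MOM ethers; then O1–C8a and C4–C4a of the pyranone, which lifts the arene edge C4a–C8a out of the acyl–oxygen bond of (4S)-4-phenyloxetan-2-one (O1, C2, C3, C4 stay together); then N–CH3, N–C6' (piperidine closure) and aryl–C2'.
- Enabling feature: ring C is a β-lactone with an arene edge inserted. The acyl carbon C4 and the ether oxygen O1 sit on adjacent arene carbons and are bridged only by C2–C3. With F at C8a (para to C6), ring A has a local two-fold axis through C6/C8a, so its two C–H bonds (each between F and OMOM) are equivalent and the piperidine can only end up at C6, not C8.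
- Forward order: aryl iodide → aryl–C2' bond → piperidine ring → N-methyl → pyranone by two-atom ring expansion of the oxetanone → MOM removal.
- Stereochemistry: C2 (S) is bought as (S)-3-hydroxy-3-phenylpropanoic acid and none of its bonds is broken afterwards. C2' (R) is set by (R)-tert-butanesulfinamide in the Grignard addition. The two centres are remote and are set independently.

Key step: step 9

Assumption: atom labels follow chromanone numbering (O1, C2, C3, C4, C4a, C5–C8, C8a) and C2'–C6' for the piperidine; the target is isolated as the free base; 5-chloropentanal is made fresh because it does not keep.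

**Route**

Step 1
Reactants: 1 5-fluorobenzene-1,3-diol
Product: 2 5-fluoro-2-iodobenzene-1,3-diol
Conditions: I2 (1.05 equiv), NaHCO3, H2O/THF, 0 °C to rt
Reagents that add atoms: iodine, II
Why: Electrophilic iodination under the I2/NaHCO3 conditions that convert resorcinol into 2-iodoresorcinol should place iodine between the two hydroxyl groups, a position that is also para (not ortho) to the deactivating fluorine.

Step 2
Reactants: 2 5-fluoro-2-iodobenzene-1,3-diol
Product: 3 5-fluoro-2-iodo-1,3-bis(methoxymethoxy)benzene
Conditions: MOMCl (2.5 equiv), i-Pr2NEt, CH2Cl2, 0 °C to rt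
Reagents that add atoms: chloromethyl methyl ether, COCCl
Why: Standard O-alkylation of phenols to MOM acetals, which later survive organomagnesium and organolithium reagents and direct the lithiation of step 9.

Step 3
Reactants: 4 5-chloropentan-1-ol
Product: 5 5-chloropentanal
Conditions: TEMPO (10 mol%), PhI(OAc)2 (1.1 equiv), CH2Cl2, rt; used at once
Reagents that add atoms: none
Why: Oxoammonium (TEMPO) oxidation of a primary alcohol stops at the aldehyde and leaves the alkyl chloride alone.

Step 4
Reactants: 5 5-chloropentanal; 6 (R)-2-methylpropane-2-sulfinamide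
Product: 7 (R,E)-N-(5-chloropentylidene)-2-methylpropane-2-sulfinamide
Conditions: CuSO4 (anhydrous), CH2Cl2, rt
Reagents that add atoms: none
Why: Dehydrative condensation of an aldehyde with tert-butanesulfinamide gives the E N-sulfinyl aldimine without racemisation at sulfur.

Step 5
Reactants: 3 5-fluoro-2-iodo-1,3-bis(methoxymethoxy)benzene; 7 (R,E)-N-(5-chloropentylidene)-2-methylpropane-2-sulfinamide
Product: 9 (R)-N-[(1R)-5-chloro-1-[4-fluoro-2,6-bis(methoxymethoxy)phenyl]pentyl]-2-methylpropane-2-sulfinamide, via arylmagnesium chloride 8 (not isolated)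
Conditions: i-PrMgCl·LiCl, THF, 0 °C; then 7, CH2Cl2, −48 °C to rt; aq NH4Cl
Reagents that add atoms: none
Why: Iodine–magnesium exchange followed by aryl Grignard addition to an N-tert-butanesulfinyl aldimine; the magnesium-chelated six-membered chair transition state (tert-butyl equatorial) should deliver the aryl group to the Si face of the (R_S,E)-imine and so set C2' as R.

Step 6
Reactants: 9 (R)-N-[(1R)-5-chloro-1-[4-fluoro-2,6-bis(methoxymethoxy)phenyl]pentyl]-2-methylpropane-2-sulfinamide
Product: 11 (2R)-2-[4-fluoro-2,6-bis(methoxymethoxy)phenyl]piperidine, via aminium chloride 10 (not isolated)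
Conditions: HCl (4 M in dioxane, 2 equiv), MeOH, 0 °C, 20 min; evaporate; K2CO3, NaI (cat.), MeCN, 60 °C
Reagents that add atoms: none
Why: Brief HCl/methanol should cleave the sulfinamide N–S bond much faster than the aryl MOM ethers, and the freed primary amine then closes the piperidine by intramolecular 6-exo-tet N-alkylation without touching the stereocentre.

Step 7
Reactants: 11 (2R)-2-[4-fluoro-2,6-bis(methoxymethoxy)phenyl]piperidine
Product: 12 (2R)-2-[4-fluoro-2,6-bis(methoxymethoxy)phenyl]-1-methylpiperidine
Conditions: aq HCHO, NaBH(OAc)3, ClCH2CH2Cl, rt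
Reagents that add atoms: formaldehyde, C=O
Why: Reductive amination (iminium reduced by triacetoxyborohydride) methylates the secondary amine once and tolerates the MOM ethers and the aryl fluoride.

Step 8
Reactants: 13 (3S)-3-hydroxy-3-phenylpropanoic acid
Product: 14 (4S)-4-phenyloxetan-2-one
Conditions: PhSO2Cl (2 equiv), pyridine, 0–5 °C; kept cold
Reagents that add atoms: none
Why: β-Lactonisation by carboxyl activation (mixed sulfonic–carboxylic anhydride, then 4-exo-trig attack of the C3 hydroxyl) does not break the C3–O bond, so the S configuration is retained.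

Step 9
Reactants: 12 (2R)-2-[4-fluoro-2,6-bis(methoxymethoxy)phenyl]-1-methylpiperidine; 14 (4S)-4-phenyloxetan-2-one
Product: 17 (2S)-5,7-bis(methoxymethoxy)-6-[(2R)-1-methylpiperidin-2-yl]-2-phenylchroman-4-one, via aryllithium 15 (not isolated), via lithium aldolate 16 (not isolated)
Conditions: n-BuLi, THF, −78 °C; cannulate into 14 (1.2 equiv), THF, −78 °C; then DMPU, −78 to 0 °C; AcOH quench
Reagents that add atoms: none
Why: Proposed new method: aryllithium 15 (from deprotonation of the only kind of ring C–H in 12, flanked by F and OMOM) attacks the strained lactone carbonyl of 14, acyl–oxygen cleavage opens the four-membered ring to aldolate 16, and its C2 alkoxide then displaces fluoride at C8a, now the β-carbon of a vinylogous acyl fluoride (C8a=C4a–C4=O), so the arene edge C4a–C8a ends up inserted into the O1–C4 bond and the oxetanone has grown by two atoms into the pyranone. The closest known reaction types are acyl–oxygen opening of β-lactones by organolithiums to β-hydroxy ketones, intramolecular SNAr of alkoxides on o-fluoroaryl ketones to chroman-4-ones, and the two-atom ring expansion of N–H β-lactams by arynes to 2,3-dihydroquinolin-4-ones; merging the first two in one flask on a β-lactone is the new part. The pyranone closes by addition–elimination at C8a through a Meisenheimer intermediate (six-membered, endo with respect to the C8a=C4a π bond, loss of LiF). No stereocentre is formed: C2 is the lactone stereocentre of 14 and none of its four bonds is touched, so (4S)-14 maps onto (2S)-17, and the remote (R)-piperidine centre is not acidic. The step needs acyl rather than alkyl C–O cleavage and mono-addition (hard, hindered aryllithium at −78 °C, inverse addition), and it needs SNAr to outrun retro-aldol cleavage and dehydration of 16 (DMPU to free the alkoxide, at most 0 °C, prompt acidic quench so that 17 is not left with base that could open it to the chalcone).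

Step 10
Reactants: 17 (2S)-5,7-bis(methoxymethoxy)-6-[(2R)-1-methylpiperidin-2-yl]-2-phenylchroman-4-one
Product: 18 (2S)-5,7-dihydroxy-6-[(2R)-1-methylpiperidin-2-yl]-2-phenylchroman-4-one
Conditions: HCl (2 M in MeOH), rt; cold aq NaHCO3 work-up
Reagents that add atoms: none
Why: Acid-catalysed acetal exchange of the two aryl MOM ethers with methanol; acid is chosen because flavanones open to chalcones (loss of the C2 configuration) under base, and room temperature should leave the benzylic amine centre untouched.

**Compound list**

1 | 5-fluorobenzene-1,3-diol | Oc1cc(O)cc(F)c1 | starting material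
2 | 5-fluoro-2-iodobenzene-1,3-diol | Oc1cc(F)cc(O)c1I | intermediate
3 | 5-fluoro-2-iodo-1,3-bis(methoxymethoxy)benzene | COCOc1cc(F)cc(OCOC)c1I | intermediate
4 | 5-chloropentan-1-ol | OCCCCCCl | starting material
5 | 5-chloropentanal | O=CCCCCCl | intermediate
6 | (R)-2-methylpropane-2-sulfinamide | CC(C)(C)[S@@](=O)N | starting material
7 | (R,E)-N-(5-chloropentylidene)-2-methylpropane-2-sulfinamide | CC(C)(C)[S@@](=O)/N=C/CCCCCl | intermediate
8 | [4-fluoro-2,6-bis(methoxymethoxy)phenyl]magnesium chloride | COCOc1cc(F)cc(OCOC)c1[Mg]Cl | intermediate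
9 | (R)-N-[(1R)-5-chloro-1-[4-fluoro-2,6-bis(methoxymethoxy)phenyl]pentyl]-2-methylpropane-2-sulfinamide | CC(C)(C)[S@@](=O)N[C@H](CCCCCl)c1c(OCOC)cc(F)cc1OCOC | intermediate
10 | (1R)-5-chloro-1-[4-fluoro-2,6-bis(methoxymethoxy)phenyl]pentan-1-aminium chloride | [NH3+][C@H](CCCCCl)c1c(OCOC)cc(F)cc1OCOC.[Cl-] | intermediate
11 | (2R)-2-[4-fluoro-2,6-bis(methoxymethoxy)phenyl]piperidine | COCOc1cc(F)cc(OCOC)c1[C@H]1CCCCN1 | intermediate
12 | (2R)-2-[4-fluoro-2,6-bis(methoxymethoxy)phenyl]-1-methylpiperidine | COCOc1cc(F)cc(OCOC)c1[C@H]1CCCCN1C | intermediate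
13 | (3S)-3-hydroxy-3-phenylpropanoic acid | OC(=O)C[C@H](O)c1ccccc1 | starting material
14 | (4S)-4-phenyloxetan-2-one | O=C1C[C@@H](c2ccccc2)O1 | intermediate
15 | [6-fluoro-2,4-bis(methoxymethoxy)-3-[(2R)-1-methylpiperidin-2-yl]phenyl]lithium | [Li]c1c(F)cc(OCOC)c([C@H]2CCCCN2C)c1OCOC | intermediate
16 | lithium (1S)-3-[6-fluoro-2,4-bis(methoxymethoxy)-3-[(2R)-1-methylpiperidin-2-yl]phenyl]-3-oxo-1-phenylpropan-1-olate | [Li+].[O-][C@@H](CC(=O)c1c(F)cc(OCOC)c([C@H]2CCCCN2C)c1OCOC)c1ccccc1 | intermediate
17 | (2S)-5,7-bis(methoxymethoxy)-6-[(2R)-1-methylpiperidin-2-yl]-2-phenylchroman-4-one | CN1CCCC[C@@H]1c1c(OCOC)cc2c(c1OCOC)C(=O)C[C@@H](c1ccccc1)O2 | intermediate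
18 | (2S)-5,7-dihydroxy-6-[(2R)-1-methylpiperidin-2-yl]-2-phenylchroman-4-one | CN1CCCC[C@@H]1c1c(O)cc2c(c1O)C(=O)C[C@@H](c1ccccc1)O2 | target

**Step count and risks**

Total steps: 10. Longest linear sequence: 7 (steps 1, 2, 5, 6, 7, 9, 10).

Steps most likely to fail:

1. Step 9 (key step). The aldolate may undergo retro-aldol cleavage or dehydration before the ring closes, which would erode the C2 configuration; the aryllithium may also add twice or enolise the lactone. Fallback, from 12 back to 17, with C2 set by a catalyst instead of being carried through a ring expansion: 12 is lithiated as in step 9 and quenched with N-methoxy-N-methylacetamide to give the methyl ketone 1-[6-fluoro-2,4-bis(methoxymethoxy)-3-[(2R)-1-methylpiperidin-2-yl]phenyl]ethan-1-one F1. Claisen formylation (HCO2Et, NaH, THF) and warming in DMF should let the formyl enolate oxygen displace fluoride to give the chromone 5,7-bis(methoxymethoxy)-6-[(2R)-1-methylpiperidin-2-yl]-4H-chromen-4-one F2. Palladium(II)/t-BuPyOX-catalysed asymmetric conjugate addition of phenylboronic acid (ligand enantiomer chosen for 2S, amine buffered as its ammonium salt) then gives 17.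

2. Step 5. The di-ortho-substituted aryl Grignard reagent may add sluggishly and with poor facial selectivity, or may deprotonate the aldimine. Fallback, from 3 back to 11, with the roles of the two carbon partners exchanged: magnesiated 3 is formylated with DMF to 4-fluoro-2,6-bis(methoxymethoxy)benzaldehyde F3. This is condensed with (S)-tert-butanesulfinamide (Ti(OEt)4) to (S,E)-N-[4-fluoro-2,6-bis(methoxymethoxy)benzylidene]-2-methylpropane-2-sulfinamide F4. The unhindered 4-chlorobutylmagnesium bromide is added through the same chelated transition state (hence the enantiomeric auxiliary) to give (S)-N-[(1R)-5-chloro-1-[4-fluoro-2,6-bis(methoxymethoxy)phenyl]pentyl]-2-methylpropane-2-sulfinamide F5, which is taken through the conditions of step 6 to 11.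

3. Step 6. The MOM ethers may be partly lost during acidic N–S cleavage. Fallback, from 3 back to 11, with no acid-labile auxiliary: magnesiated 3 is added to 5-chloropentanenitrile and the resulting metallo-imine alkylates itself to the cyclic imine 6-[4-fluoro-2,6-bis(methoxymethoxy)phenyl]-2,3,4,5-tetrahydropyridine F6. F6 is reduced to 11 by iridium-catalysed asymmetric hydrogenation of the cyclic imine (or an (R)-selective imine reductase).

**Further compounds**

F1 | step 9 | 1-[6-fluoro-2,4-bis(methoxymethoxy)-3-[(2R)-1-methylpiperidin-2-yl]phenyl]ethan-1-one | CC(=O)c1c(F)cc(OCOC)c([C@H]2CCCCN2C)c1OCOC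
F2 | step 9 | 5,7-bis(methoxymethoxy)-6-[(2R)-1-methylpiperidin-2-yl]-4H-chromen-4-one | COCOc1cc2occc(=O)c2c(OCOC)c1[C@H]1CCCCN1C
F3 | step 5 | 4-fluoro-2,6-bis(methoxymethoxy)benzaldehyde | COCOc1cc(F)cc(OCOC)c1C=O
F4 | step 5 | (S,E)-N-[4-fluoro-2,6-bis(methoxymethoxy)benzylidene]-2-methylpropane-2-sulfinamide | CC(C)(C)[S@](=O)/N=C/c1c(OCOC)cc(F)cc1OCOC
F5 | step 5 | (S)-N-[(1R)-5-chloro-1-[4-fluoro-2,6-bis(methoxymethoxy)phenyl]pentyl]-2-methylpropane-2-sulfinamide | CC(C)(C)[S@](=O)N[C@H](CCCCCl)c1c(OCOC)cc(F)cc1OCOC
F6 | step 6 | 6-[4-fluoro-2,6-bis(methoxymethoxy)phenyl]-2,3,4,5-tetrahydropyridine | COCOc1cc(F)cc(OCOC)c1C1=NCCCC1
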